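A process chemist running a kinetic resolution with a racemization catalyst wants to know whether the catalyst turns it into a dynamic one, in which exchange refills the faster hand.

| flask | left-handed substrate | right-handed substrate | reagent | racemization catalyst | remark | time |
|---|---|---|---|---|---|---|
| noon | 0.12 M | 0.12 M | 4 equiv | 0.067 mol% | run made earlier |  |
| dawn | 0.12 M | 0.12 M | 4 equiv | 0.15 mol% | run made earlier |  |
| flask | 0.12 M | 0.12 M | 4.00 equiv | 0.1 mol% |  | 2.5 min |

| run | time / min | left-handed product / % | right-handed product / % | left-handed substrate / % |
|---|---|---|---|---|
| noon | 0.500 | 15 | 2 | 31 |
| noon | 1.00 | 27 | 3 | 24 |
| noon | 1.50 | 33 | 6 | 17 |
| noon | 2.00 | 39 | 10 | 13 |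
| noon | 2.50 | 42 | 11 | 7 |
| dawn | 0.200 | 6 | 1 | 45 |
| dawn | 0.667 | 16 | 5 | 29 |
| dawn | 1.33 | 30 | 5 | 18 |
| dawn | 2.00 | 38 | 8 | 12 |
| dawn | 2.50 | 41 | 13 | 9 |

(standard deviation of a reading: 1.5 percentage points)

- reagent is single-handed; left-handed substrate and right-handed substrate are mirror images of each other, charged as a racemate, each of them at the stated concentration
- the numbers in the tables scatter by 1.5 percentage points (one standard deviation)
- an excess is the difference of the two amounts in percent of their sum
- an excess is below zero if the other one leads
- the handed part of reagent does not stay in what it makes, so the products of the two hands are mirror images too

- left-handed product and right-handed product together, in percent of the left-handed substrate and right-handed substrate charged together, at 2.5 min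
- excess of left-handed product over right-handed product in the product at 2.5 min
- whether the exchange between left-handed substrate and right-handed substrate keeps pace with the reaction: how far the product's excess at 2.5 min gets from its value without exchange to its value with instant exchange (above 80% keeps pace, below 20% hardly takes part, else lags behind)

Take the balance of the left hand, in fractions of the charge. Reagent turns left-handed substrate into left-handed product, which leaves their sum unchanged, so a change in that sum is exchange.

surplus = left-handed substrate + left-handed product − 0.5

At 2.50 min the noon run gives −1 percentage point and the dawn run 0 points, a mean of −0.5 points.

The bench rule says that, with charges and time held, more catalyst gives more exchange, so with a loading ratio of 2.24 the dawn surplus should be about twice the noon one. These two readings cannot show that: they stand 1 point apart, less than the scatter of a single reading. The border comes from the levelling distance, the amount that must cross to bring the two substrates level. With right-handed substrate taken as its charge minus right-handed product, the mean readings give: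

levelling distance = 15 points

One standard deviation of the mean surplus is therefore 10.0% of that distance. Call surplus over levelling distance the level share. Two standard deviations above the mean, the readings allow 16.7% as the upper level share, which is lower than 20%. Taking the level share as my stand-in for the share of the way asked about, my call is that exchange hardly takes part. The flask's loading lies between the two runs, so I average their readings and get a product total of 53.5% with excess 55.1%.

The forecast, reckoned from rate constants, says a product total of 53.5% (51.5% to 55.5%), excess 57% (53% to 61%), and that exchange hardly takes part, holding that “exchange is undetectable”. Its excess is higher than mine.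

The flask gives a product total of 53.1% and excess 53.6%, and exchange hardly takes part, with the product's excess 3.9% of the way along.

    reagent + left-handed substrate → left-handed product (k = 0.0275 M⁻¹ s⁻¹)
    left-handed substrate + racemization catalyst ⇌ right-handed substrate + racemization catalyst, rate k2*[racemization catalyst]*[left-handed substrate] forward; the back reaction follows from the equilibrium constant (k = 50.1 M⁻¹ s⁻¹)
    reagent + right-handed substrate → right-handed product (k = 0.00476 M⁻¹ s⁻¹)
    racemization catalyst → spent catalyst (k = 0.0811 s⁻¹)
    racemization catalyst ⇌ dormant form (K = 1.40, k = 0.100 s⁻¹)

The half-life of racemization catalyst towards spent catalyst, by that step alone, is 0.14 min, shorter than the 1.0 min half-life of left-handed substrate by its reaction at 0.707 min. At 2.50 min spent catalyst stands at 98.4% of the catalyst charged. The flask's surplus is 0.66 points, a level share of 4.84%, lower than the upper 16.7%. The neighbour flask with 6.80 equiv of reagent reaches excess 42.1% and a level share of 6.76%.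

The runs are simulated with made-up constants, and the scatter is random.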